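**Strategy.** The dihydropyran ring (O1, C2, C3, C4, C4a, C8a) is made by expanding a spiro-oxolane. Iodine(III) oxidation of the anisole ring A of an open-chain (S)-1,3-diarylpropan-1-ol makes the tether-bearing carbon para to the C6 methoxy group (future C8a) electrophilic; the carbinol oxygen closes a five-membered spiro ring there (O1, C2, C3, C4, C8a), and a 1,2-shift of C4 to C4a, the only free neighbour because C8 carries prenyl, enlarges it to the chroman and restores aromaticity. The precursor already holds both prenyl groups, carbamate-masked phenols and the C2 stereocentre, set by asymmetric transfer hydrogenation of a chalcone.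

Key step: step 8

Remark: C2 of the target is (S) by CIP; "prenyl" means 3-methylbut-2-en-1-yl; tributyl(3-methylbut-2-en-1-yl)stannane is taken as a purchasable reagent.

Step 1
Reactants: 1 2-bromo-3-hydroxy-4-methoxybenzaldehyde
Product: 2 2-bromo-3-formyl-6-methoxyphenyl N,N-diethylcarbamate
Conditions: Et2NCOCl, K2CO3, MeCN, reflux
Reagents that add atoms: N,N-diethylcarbamoyl chloride CCN(CC)C(Cl)=O
Why: Carbamoylation of the phenoxide (nucleophilic acyl substitution) masks the future O7 as a base-stable, poorly electron-donating group that survives the aldol step and keeps this oxygen from directing the later oxidation.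

Step 2
Reactants: 2 2-bromo-3-formyl-6-methoxyphenyl N,N-diethylcarbamate
Product: 3 3-formyl-6-methoxy-2-(3-methylbut-2-en-1-yl)phenyl N,N-diethylcarbamate
Conditions: Bu3Sn-prenyl, Pd(PPh3)4 (cat.), DMF, 100 °C
Reagents that add atoms: tributyl(3-methylbut-2-en-1-yl)stannane CCCC[Sn](CCCC)(CCCC)CC=C(C)C
Why: Stille coupling; the ortho-formyl group activates the C–Br bond for oxidative addition and the prenyl unit should be transferred at its unsubstituted terminus to give the linear prenyl arene.

Step 3
Reactants: 4 2',3',4'-trihydroxyacetophenone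
Product: 5 4-acetyl-3-hydroxy-1,2-phenylene bis(N,N-diethylcarbamate)
Conditions: Et2NCOCl (2.1 equiv), K2CO3, acetone, 55 °C, Ar
Reagents that add atoms: N,N-diethylcarbamoyl chloride CCN(CC)C(Cl)=O
Why: The 2-OH is locked in a hydrogen bond to the acetyl carbonyl, so carbamoylation (nucleophilic acyl substitution) should take only the 4- and 3-hydroxyls.

Step 4
Reactants: 5 4-acetyl-3-hydroxy-1,2-phenylene bis(N,N-diethylcarbamate)
Product: 6 4-acetyl-3-(trifluoromethanesulfonyloxy)-1,2-phenylene bis(N,N-diethylcarbamate)
Conditions: Tf2O, pyridine, CH2Cl2, 0 °C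
Reagents that add atoms: trifluoromethanesulfonic anhydride O=S(=O)(OS(=O)(=O)C(F)(F)F)C(F)(F)F
Why: O-Sulfonylation of the remaining chelated phenol turns the future C2' into a cross-coupling site.

Step 5
Reactants: 6 4-acetyl-3-(trifluoromethanesulfonyloxy)-1,2-phenylene bis(N,N-diethylcarbamate)
Product: 7 4-acetyl-3-(3-methylbut-2-en-1-yl)-1,2-phenylene bis(N,N-diethylcarbamate)
Conditions: Bu3Sn-prenyl, Pd(PPh3)4 (cat.), LiCl, DMF, 90 °C
Reagents that add atoms: tributyl(3-methylbut-2-en-1-yl)stannane CCCC[Sn](CCCC)(CCCC)CC=C(C)C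
Why: Stille coupling of an ortho-acyl aryl triflate, with chloride promoting transmetalation; the aryl carbamates are inert to palladium(0).

Step 6
Reactants: 7 4-acetyl-3-(3-methylbut-2-en-1-yl)-1,2-phenylene bis(N,N-diethylcarbamate); 3 3-formyl-6-methoxy-2-(3-methylbut-2-en-1-yl)phenyl N,N-diethylcarbamate
Product: 8 (E)-1-[3,4-bis(diethylcarbamoyloxy)-2-prenylphenyl]-3-[3-(diethylcarbamoyloxy)-4-methoxy-2-prenylphenyl]prop-2-en-1-one
Conditions: KOH, EtOH, 0 °C → rt
Reagents that add atoms: none
Why: Claisen–Schmidt aldol condensation; the methyl ketone is the only enolizable partner, dehydration gives the conjugated (E)-enone, and N,N-dialkylcarbamates should resist hydroxide at room temperature.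

Step 7
Reactants: 8 (E)-1-[3,4-bis(diethylcarbamoyloxy)-2-prenylphenyl]-3-[3-(diethylcarbamoyloxy)-4-methoxy-2-prenylphenyl]prop-2-en-1-one
Product: 10 (S)-1-[3,4-bis(diethylcarbamoyloxy)-2-prenylphenyl]-3-[3-(diethylcarbamoyloxy)-4-methoxy-2-prenylphenyl]propan-1-ol, via dihydrochalcone 9 (not isolated)
Conditions: RuCl[(S,S)-TsDPEN](p-cymene) (cat.), HCO2H/Et3N (5:2), EtOAc, 40 °C
Reagents that add atoms: none
Why: Noyori–Ikariya asymmetric transfer hydrogenation, in which conjugate reduction of the enone precedes outer-sphere hydride transfer to the aryl ketone; the (S,S)-ligand places the aryl group next to the η6-arene (CH/π contact) and should deliver hydride to give the (S)-carbinol, while the isolated trisubstituted alkenes are not reduced.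

Step 8
Reactants: 10 (S)-1-[3,4-bis(diethylcarbamoyloxy)-2-prenylphenyl]-3-[3-(diethylcarbamoyloxy)-4-methoxy-2-prenylphenyl]propan-1-ol
Product: 12 (2S)-7,3',4'-tris(diethylcarbamoyloxy)-6-methoxy-8,2'-diprenylflavan, via spiro-oxolane oxocarbenium ion 11 (not isolated)
Conditions: PhI(OCOCF3)2 (1.05 equiv), (CF3)2CHOH/CH2Cl2 (1:1), −20 → 0 °C; then aq. NaHCO3
Reagents that add atoms: none
Why: PhI(OCOCF3)2 in HFIP oxidises the most electron-rich arene, the ring A anisole (ring B is deactivated by two carbamates), and the carbinol oxygen adds to the tether-bearing carbon para to OMe (5-exo-trig, spiro closure of the oxolane O1–C2–C3–C4–C8a), giving after the second electron transfer the oxocarbenium ion 11. A 1,2-shift of C4 from C8a to C4a (Wagner–Meerwein shift of the dienone–phenol type) then expands the oxolane to the dihydropyran, leaving a cation stabilised by O1, and loss of the C4a proton restores aromaticity. The closest known reaction type is the iodine(III)-mediated oxidative ipso-cyclisation/1,2-shift of 3-(4-methoxyaryl)propan-1-ols to 6-methoxychromans. No stereocentre is created in the product: the spiro carbon is transient so both epimers of 11 converge, and C2 keeps its (S) configuration because the C2–O bond is never broken and the electron-poor ring B disfavours benzylic ionisation. The step needs ipso attack instead of direct attack at C4a, carbon instead of oxygen migration, and migration to C4a instead of C8: the methoxy group para to the ipso carbon together with the poorly donating carbamate on O7 directs the attack, the O1-stabilised cation favours carbon migration, and the prenyl group blocks C8 while only C4a carries a proton to lose.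

Step 9
Reactants: 12 (2S)-7,3',4'-tris(diethylcarbamoyloxy)-6-methoxy-8,2'-diprenylflavan
Product: 13 4-[(2S)-7-hydroxy-6-methoxy-8-(3-methylbut-2-en-1-yl)-3,4-dihydro-2H-chromen-2-yl]-3-(3-methylbut-2-en-1-yl)benzene-1,2-diol
Conditions: LiAlH4 (excess), THF, 0 °C → reflux; Rochelle salt, then dilute citric acid, Ar
Reagents that add atoms: none
Why: Reductive cleavage of aryl carbamates: hydride attack at the three carbamate carbonyls expels the phenoxides, while the aryl methyl ether, the benzylic ether, the prenyl alkenes and the C2 stereocentre are inert to LiAlH4.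

**Compound list**

1 | 2-bromo-3-hydroxy-4-methoxybenzaldehyde | COc1ccc(C=O)c(Br)c1O | starting material
2 | 2-bromo-3-formyl-6-methoxyphenyl N,N-diethylcarbamate | COc1ccc(C=O)c(Br)c1OC(=O)N(CC)CC | intermediate
3 | 3-formyl-6-methoxy-2-(3-methylbut-2-en-1-yl)phenyl N,N-diethylcarbamate | COc1ccc(C=O)c(CC=C(C)C)c1OC(=O)N(CC)CC | intermediate
4 | 2',3',4'-trihydroxyacetophenone | CC(=O)c1ccc(O)c(O)c1O | starting material
5 | 4-acetyl-3-hydroxy-1,2-phenylene bis(N,N-diethylcarbamate) | CC(=O)c1ccc(OC(=O)N(CC)CC)c(OC(=O)N(CC)CC)c1O | intermediate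
6 | 4-acetyl-3-(trifluoromethanesulfonyloxy)-1,2-phenylene bis(N,N-diethylcarbamate) | CC(=O)c1ccc(OC(=O)N(CC)CC)c(OC(=O)N(CC)CC)c1OS(=O)(=O)C(F)(F)F | intermediate
7 | 4-acetyl-3-(3-methylbut-2-en-1-yl)-1,2-phenylene bis(N,N-diethylcarbamate) | CC(=O)c1ccc(OC(=O)N(CC)CC)c(OC(=O)N(CC)CC)c1CC=C(C)C | intermediate
8 | (E)-1-[3,4-bis(diethylcarbamoyloxy)-2-prenylphenyl]-3-[3-(diethylcarbamoyloxy)-4-methoxy-2-prenylphenyl]prop-2-en-1-one | O=C(/C=C/c1ccc(OC)c(OC(=O)N(CC)CC)c1CC=C(C)C)c1ccc(OC(=O)N(CC)CC)c(OC(=O)N(CC)CC)c1CC=C(C)C | intermediate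
9 | 1-[3,4-bis(diethylcarbamoyloxy)-2-prenylphenyl]-3-[3-(diethylcarbamoyloxy)-4-methoxy-2-prenylphenyl]propan-1-one (dihydrochalcone) | O=C(CCc1ccc(OC)c(OC(=O)N(CC)CC)c1CC=C(C)C)c1ccc(OC(=O)N(CC)CC)c(OC(=O)N(CC)CC)c1CC=C(C)C | intermediate (not isolated)
10 | (S)-1-[3,4-bis(diethylcarbamoyloxy)-2-prenylphenyl]-3-[3-(diethylcarbamoyloxy)-4-methoxy-2-prenylphenyl]propan-1-ol | O[C@H](c1ccc(OC(=O)N(CC)CC)c(OC(=O)N(CC)CC)c1CC=C(C)C)CCc1ccc(OC)c(OC(=O)N(CC)CC)c1CC=C(C)C | intermediate
11 | (2S)-2-[3,4-bis(diethylcarbamoyloxy)-2-prenylphenyl]-7-(diethylcarbamoyloxy)-8-methoxy-6-prenyl-1-oxaspiro[4.5]deca-6,9-dien-8-ylium trifluoroacetate (both spiro epimers) | C[O+]=C1C=CC2(O[C@H](c3ccc(OC(=O)N(CC)CC)c(OC(=O)N(CC)CC)c3CC=C(C)C)CC2)C(CC=C(C)C)=C1OC(=O)N(CC)CC.[O-]C(=O)C(F)(F)F | intermediate (not isolated)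
12 | (2S)-7,3',4'-tris(diethylcarbamoyloxy)-6-methoxy-8,2'-diprenylflavan | COc1cc2c(c(CC=C(C)C)c1OC(=O)N(CC)CC)O[C@H](c1ccc(OC(=O)N(CC)CC)c(OC(=O)N(CC)CC)c1CC=C(C)C)CC2 | intermediate
13 | 4-[(2S)-7-hydroxy-6-methoxy-8-(3-methylbut-2-en-1-yl)-3,4-dihydro-2H-chromen-2-yl]-3-(3-methylbut-2-en-1-yl)benzene-1,2-diol | COc1cc2c(c(CC=C(C)C)c1O)O[C@H](c1ccc(O)c(O)c1CC=C(C)C)CC2 | target

**Step count.** Total: 9 steps. Longest linear sequence: 7 steps (steps 3–9, from 4).

**Steps most likely to fail**

Step 8. The iodine(III) reagent or the liberated trifluoroacetic acid may attack the prenyl double bonds. The more electron-rich product may be oxidised further. The cation may also be intercepted, with loss of the O-methyl or of the prenyl group, before the 1,2-shift. The fallback separates dearomatisation from ring expansion and avoids iodine(III) and acid in the oxidation. It sets out from 10: constant-current anodic oxidation (graphite anode, LiClO4, MeOH, 2,6-lutidine, 0 °C) should give, by ipso capture and methanol trapping, the neutral and isolable (2S)-2-[3,4-bis(diethylcarbamoyloxy)-2-prenylphenyl]-8,8-dimethoxy-6-prenyl-1-oxaspiro[4.5]deca-6,9-dien-7-yl N,N-diethylcarbamate F1. Brief treatment of this spiro quinone monoketal with BF3·OEt2 (CH2Cl2, −78 °C) should ionise the ketal to the same cation as in 11, and the 1,2-shift with loss of methanol returns to the route at 12.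

Step 7. Conjugate reduction of the hindered, electron-rich enone may be slow, so that 1,2-reduction to the allylic alcohol competes, and the ortho-prenyl group may erode facial selectivity at the ketone. The fallback sets out from 8: copper hydride conjugate reduction (Stryker's reagent cat., PhSiH3, toluene, rt) with isolation of the dihydrochalcone 9, then Corey–Bakshi–Shibata reduction with (R)-Me-CBS and catecholborane (toluene, −78 °C; catecholborane spares the prenyl alkenes) should give the (S)-alcohol and return to the route at 10. This fallback makes no new compound (F0).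

Step 5. Transmetalation at the aryl palladium species flanked by two ortho substituents may be sluggish, and allylic transposition may deliver the 1,1-dimethylallyl isomer instead of the prenyl group. The fallback sets out from 6: Stille coupling with allyltributylstannane (Pd(PPh3)4, LiCl, DMF, 80 °C), which has no regiochemical ambiguity, should give 4-acetyl-3-(prop-2-en-1-yl)-1,2-phenylene bis(N,N-diethylcarbamate) F2. Olefin cross-metathesis with 2-methyl-2-butene (Grubbs second-generation catalyst, CH2Cl2, 40 °C) then builds the prenyl group and returns to the route at 7.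

**Further compounds**

F1 | step 8 | (2S)-2-[3,4-bis(diethylcarbamoyloxy)-2-prenylphenyl]-8,8-dimethoxy-6-prenyl-1-oxaspiro[4.5]deca-6,9-dien-7-yl N,N-diethylcarbamate | COC1(OC)C=CC2(O[C@H](c3ccc(OC(=O)N(CC)CC)c(OC(=O)N(CC)CC)c3CC=C(C)C)CC2)C(CC=C(C)C)=C1OC(=O)N(CC)CC
F0 | step 7 | none | none
F2 | step 5 | 4-acetyl-3-(prop-2-en-1-yl)-1,2-phenylene bis(N,N-diethylcarbamate) | CC(=O)c1ccc(OC(=O)N(CC)CC)c(OC(=O)N(CC)CC)c1CC=C
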